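**Retrosynthetic overview**
- The target is cut twice at the quaternary carbon: a double Michael addition of fragment C, (6S)-6-methyloxane-2,4-dione, to two molecules of a silyl-protected 14-membered enedione macrodiolide, with desilylation last.
- The macrodiolide comes from oxidation of a macrocyclic allylic alcohol, whose ring is closed by an intramolecular Nozaki–Hiyama–Kishi coupling of an aldehyde with an (E)-beta-iodoacrylate ester.
- The open chain is joined at the (Z)-enoate by an Ando-type Horner–Wadsworth–Emmons reaction between fragment A (phosphonoacetate of (S)-hex-5-en-2-ol) and fragment B (anti-configured alpha-silyloxy aldehyde carrying the iodoacrylate).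
- Stereocentres: fragment C by Noyori hydrogenation of methyl acetoacetate; fragment A by ketoreductase reduction of hex-5-en-2-one; fragment B by Sharpless epoxidation of (E)-crotyl alcohol followed by C3-selective epoxide opening with inversion.
- Ring order: the oxanedione ring first (step 3), then the 14-membered ring (step 17, made once and used twice); the two are joined in step 19.

Assumption: the quaternary carbon carries two identical macrolide units and is not a stereocentre, and the (R) configuration at the two carbons next to it is taken to be the one the macrocycle itself favours in the reversible conjugate addition. TBS = tert-butyldimethylsilyl.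

**Step 1**
Reactants: 1 methyl 3-oxobutanoate
Product: 2 methyl (3S)-3-hydroxybutanoate
Conditions: H2 (50 atm), RuCl2[(S)-BINAP] (0.1 mol%), MeOH, 30 °C
Reagents that add atoms: none
Why: Noyori asymmetric hydrogenation, in which the chelated beta-keto ester is reduced on one carbonyl face by the (S)-BINAP–ruthenium hydride to give the (S) alcohol in high ee.

**Step 2**
Reactants: 2 methyl (3S)-3-hydroxybutanoate; 3 tert-butyl acetate
Product: 5 tert-butyl (5S)-5-hydroxy-3-oxohexanoate, via lithium enolate of tert-butyl acetate 4 (not isolated)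
Conditions: 3 (3.3 equiv), LiN(i-Pr)2 (3.3 equiv), THF, −78 °C; then 2, −78 → −25 °C; 1 M HCl quench
Reagents that add atoms: none
Why: Crossed Claisen condensation in which excess enolate (one equivalent each for the free hydroxyl, the acylation and the acidic product) attacks the methyl ester while the hindered tert-butyl ester does not self-condense, leaving the stereocentre untouched.

**Step 3**
Reactants: 5 tert-butyl (5S)-5-hydroxy-3-oxohexanoate
Product: 7 (6S)-6-methyloxane-2,4-dione, via (5S)-5-hydroxy-3-oxohexanoic acid 6 (not isolated)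
Conditions: CF3CO2H, CH2Cl2, 0 °C → rt
Reagents that add atoms: none
Why: Acidolysis of the tert-butyl ester followed by six-membered lactonisation, which is faster than decarboxylation at room temperature and gives the enolised beta-keto lactone without touching the stereocentre.

**Step 4**
Reactants: 8 hex-5-en-2-one
Product: 9 (2S)-hex-5-en-2-ol
Conditions: ketoreductase (Prelog-selective, NADPH-dependent), NADP+ (cat.), i-PrOH (15% v/v), phosphate buffer pH 7.0, 30 °C
Reagents that add atoms: none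
Why: Enzymatic asymmetric ketone reduction, in which the ketoreductase delivers hydride from NADPH to the Re face of the methyl ketone to give the (S) alcohol in >99% ee, with isopropanol recycling the cofactor.

**Step 5**
Reactants: 9 (2S)-hex-5-en-2-ol; 10 bromoacetyl bromide
Product: 11 (2S)-hex-5-en-2-yl bromoacetate
Conditions: 10 (1.2 equiv), pyridine, CH2Cl2, 0 °C
Reagents that add atoms: none
Why: O-Acylation of a secondary alcohol by an acyl bromide, which does not involve the stereocentre.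

**Step 6**
Reactants: 11 (2S)-hex-5-en-2-yl bromoacetate
Product: 12 (2S)-hex-5-en-2-yl (diphenoxyphosphoryl)acetate
Conditions: (PhO)2P(O)H, Et3N, CH2Cl2, 0 °C → rt
Reagents that add atoms: diphenyl phosphite, O=[PH](Oc1ccccc1)Oc1ccccc1
Why: Michaelis–Becker-type P-alkylation of the phosphite by the activated alpha-bromo ester under amine base, the standard entry to Ando phosphonates.

**Step 7**
Reactants: 13 (2E)-but-2-en-1-ol
Product: 14 [(2R,3R)-3-methyloxiran-2-yl]methanol
Conditions: Ti(OiPr)4 (5 mol%), D-(−)-diisopropyl tartrate (6 mol%), t-BuOOH (anhydrous, 2 equiv), 4 Å molecular sieves, CH2Cl2, −20 °C; non-aqueous work-up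
Reagents that add atoms: tert-butyl hydroperoxide, CC(C)(C)OO
Why: Catalytic Sharpless asymmetric epoxidation, in which the titanium–D-tartrate complex delivers the peroxide oxygen to one face of the E allylic alcohol and sets both epoxide centres as (2R,3R).

**Step 8**
Reactants: 14 [(2R,3R)-3-methyloxiran-2-yl]methanol
Product: 15 (2S,3R)-3,4-dihydroxybutan-2-yl benzoate
Conditions: PhCO2H (1.2 equiv), Ti(OiPr)4 (1.5 equiv), CH2Cl2, rt; aqueous tartaric acid work-up
Reagents that add atoms: benzoic acid, OC(=O)c1ccccc1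
Why: Titanium-mediated regioselective epoxide opening (Sharpless C3-opening of 2,3-epoxy alcohols), in which benzoate attacks C3 of the titanium-bound epoxy alcohol with inversion to give the anti arrangement and marks the C3 oxygen as an ester.

**Step 9**
Reactants: 15 (2S,3R)-3,4-dihydroxybutan-2-yl benzoate
Product: 16 (2S,3R)-3,4-bis[(tert-butyldimethylsilyl)oxy]butan-2-yl benzoate
Conditions: TBSOTf (2.4 equiv), 2,6-lutidine, CH2Cl2, −78 → 0 °C
Reagents that add atoms: tert-butyldimethylsilyl trifluoromethanesulfonate, CC(C)(C)[Si](C)(C)OS(=O)(=O)C(F)(F)F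
Why: Silyl ether formation on both hydroxyls with a silyl triflate and a hindered base at low temperature, conditions under which the benzoate does not migrate.

**Step 10**
Reactants: 16 (2S,3R)-3,4-bis[(tert-butyldimethylsilyl)oxy]butan-2-yl benzoate
Product: 17 (2S,3R)-3,4-bis[(tert-butyldimethylsilyl)oxy]butan-2-ol
Conditions: i-Bu2AlH (2.2 equiv), CH2Cl2, −78 °C; aqueous sodium potassium tartrate work-up
Reagents that add atoms: none
Why: Reductive ester cleavage, chosen because the aluminium alkoxide formed at −78 °C does not trigger the 1,2-silyl migration that basic methanolysis could cause.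

**Step 11**
Reactants: 18 prop-2-ynoic acid
Product: 19 (2E)-3-iodoprop-2-enoic acid
Conditions: 57% aq. HI, 95 °C
Reagents that add atoms: hydrogen iodide, I
Why: Hydroiodination of an ynoic acid by conjugate addition of iodide, with heating to equilibrate the kinetic Z adduct to the more stable E acid.

**Step 12**
Reactants: 17 (2S,3R)-3,4-bis[(tert-butyldimethylsilyl)oxy]butan-2-ol; 19 (2E)-3-iodoprop-2-enoic acid
Product: 20 (2S,3R)-3,4-bis[(tert-butyldimethylsilyl)oxy]butan-2-yl (2E)-3-iodoprop-2-enoate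
Conditions: N,N'-diisopropylcarbodiimide, DMAP (0.1 equiv), CH2Cl2, 0 °C → rt
Reagents that add atoms: none
Why: Steglich esterification with retention at the carbinol carbon, using the thermodynamically stable E acid so that DMAP cannot change the alkene geometry.

**Step 13**
Reactants: 20 (2S,3R)-3,4-bis[(tert-butyldimethylsilyl)oxy]butan-2-yl (2E)-3-iodoprop-2-enoate
Product: 21 (2S,3R)-3-[(tert-butyldimethylsilyl)oxy]-4-hydroxybutan-2-yl (2E)-3-iodoprop-2-enoate
Conditions: HF·pyridine, pyridine, THF, 0 °C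
Reagents that add atoms: none
Why: Selective desilylation in which buffered HF·pyridine removes the less hindered primary silyl ether, the mildly acidic medium avoiding acyl and silyl migration.

**Step 14**
Reactants: 21 (2S,3R)-3-[(tert-butyldimethylsilyl)oxy]-4-hydroxybutan-2-yl (2E)-3-iodoprop-2-enoate
Product: 22 (2S,3S)-3-[(tert-butyldimethylsilyl)oxy]-4-oxobutan-2-yl (2E)-3-iodoprop-2-enoate
Conditions: Dess–Martin periodinane, pyridine, CH2Cl2, 0 °C → rt; used at once
Reagents that add atoms: none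
Why: Dess–Martin oxidation under buffered, non-basic conditions, so the alpha-silyloxy aldehyde neither epimerises nor eliminates (the descriptor changes only through priority rules).

**Step 15**
Reactants: 12 (2S)-hex-5-en-2-yl (diphenoxyphosphoryl)acetate; 22 (2S,3S)-3-[(tert-butyldimethylsilyl)oxy]-4-oxobutan-2-yl (2E)-3-iodoprop-2-enoate
Product: 24 (2S)-hex-5-en-2-yl (2Z,4R,5S)-4-[(tert-butyldimethylsilyl)oxy]-5-{[(2E)-3-iodoprop-2-enoyl]oxy}hex-2-enoate, via sodium phosphonate carbanion 23 (not isolated)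
Conditions: 12, NaH, THF, 0 °C; then 22, −78 → −20 °C
Reagents that add atoms: none
Why: Ando-modified Horner–Wadsworth–Emmons olefination, in which the diaryl phosphonate collapses fast from the kinetic adduct to give the Z enoate, particularly with alpha-oxygenated aldehydes, and joins fragments A and B without a free delta-hydroxyl ever facing the Z ester.

**Step 16**
Reactants: 24 (the Z-enoate from step 15)
Product: 26 (2S)-5-oxopentan-2-yl (2Z,4R,5S)-4-[(tert-butyldimethylsilyl)oxy]-5-{[(2E)-3-iodoprop-2-enoyl]oxy}hex-2-enoate, via vicinal diol 25 (not isolated)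
Conditions: OsO4 (2 mol%), NaIO4 (4 equiv), 2,6-lutidine, dioxane/H2O (3:1), rt
Reagents that add atoms: osmium tetroxide OsO4, O=[Os](=O)(=O)=O (catalytic oxygen carrier); sodium periodate NaIO4, [Na+].[O-]I(=O)(=O)=O (terminal oxidant)
Why: Lemieux–Johnson oxidative cleavage, selective because OsO4 dihydroxylates the electron-rich terminal alkene far faster than the two acceptor-substituted alkenes.

**Step 17**
Reactants: 26 (the aldehyde from step 16)
Product: 27 (3Z,5R,6S,9E,11RS,14S)-5-[(tert-butyldimethylsilyl)oxy]-11-hydroxy-6,14-dimethyl-1,7-dioxacyclotetradeca-3,9-diene-2,8-dione (both C11 epimers)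
Conditions: CrCl2 (10 equiv), NiCl2 (0.1 equiv), degassed DMSO, rt, 0.002 M (slow addition of 26)
Reagents that add atoms: none
Why: Intramolecular Nozaki–Hiyama–Kishi coupling, in which zerovalent nickel inserts into the C–I bond, the alkenyl group passes to trivalent chromium and adds chemoselectively to the aldehyde under high dilution, the new carbinol centre forming without control because it is erased in the next step.

**Step 18**
Reactants: 27 (the macrocyclic allylic alcohol)
Product: 28 (3Z,5R,6S,9E,14S)-5-[(tert-butyldimethylsilyl)oxy]-6,14-dimethyl-1,7-dioxacyclotetradeca-3,9-diene-2,8,11-trione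
Conditions: Dess–Martin periodinane, pyridine, CH2Cl2, rt
Reagents that add atoms: none
Why: Dess–Martin oxidation of the allylic alcohol, in which both epimers converge on the single E enedione.

**Step 19**
Reactants: 7 (6S)-6-methyloxane-2,4-dione (1.0 equiv); 28 (the enedione macrodiolide, 2.5 equiv)
Product: 30 (6S)-3,3-bis{(3Z,5R,6S,9R,14S)-5-[(tert-butyldimethylsilyl)oxy]-6,14-dimethyl-2,8,11-trioxo-1,7-dioxacyclotetradec-3-en-9-yl}-6-methyloxane-2,4-dione, via mono-Michael adduct 29 (not isolated)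
Conditions: Et3N (0.3 equiv), CH2Cl2 (1 M in 28), rt → 40 °C; excess 28 recovered
Reagents that add atoms: none
Why: Double Michael addition in which the enolised beta-keto lactone attacks the enedione at the carbon beta to the ketone (alpha to the ester), the still enolisable mono-adduct adds to a second enedione to build the quaternary carbon, and each new (R) centre comes from attack on the outer face of the macrocycle, the reversibility under amine base letting the more stable adduct accumulate.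

**Step 20**
Reactants: 30 (the bis-silyl ether)
Product: 31 (6S)-3,3-bis[(3Z,5R,6S,9R,14S)-5-hydroxy-6,14-dimethyl-2,8,11-trioxo-1,7-dioxacyclotetradec-3-en-9-yl]-6-methyloxane-2,4-dione (CNP0083691.2)
Conditions: HF·pyridine, pyridine, THF, 0 °C → rt
Reagents that add atoms: none
Why: Fluoride-mediated desilylation under buffered, weakly acidic conditions, which spares the non-enolisable beta-keto lactone and avoids the acyl migration or butenolide formation that basic fluoride would invite.

**Compound list**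
1 | methyl 3-oxobutanoate | CC(=O)CC(=O)OC | starting material
2 | methyl (3S)-3-hydroxybutanoate | C[C@H](O)CC(=O)OC | intermediate
3 | tert-butyl acetate | CC(=O)OC(C)(C)C | starting material
4 | lithium enolate of tert-butyl acetate (formed in the flask) | [Li+].[O-]C(=C)OC(C)(C)C | intermediate
5 | tert-butyl (5S)-5-hydroxy-3-oxohexanoate | C[C@H](O)CC(=O)CC(=O)OC(C)(C)C | intermediate
6 | (5S)-5-hydroxy-3-oxohexanoic acid (formed in the flask) | C[C@H](O)CC(=O)CC(=O)O | intermediate
7 | (6S)-6-methyloxane-2,4-dione, fragment C (enol tautomer: (6S)-4-hydroxy-6-methyl-5,6-dihydro-2H-pyran-2-one) | C[C@H]1CC(=O)CC(=O)O1 | intermediate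
8 | hex-5-en-2-one | CC(=O)CCC=C | starting material
9 | (2S)-hex-5-en-2-ol | C[C@H](O)CCC=C | intermediate
10 | bromoacetyl bromide | BrCC(Br)=O | starting material
11 | (2S)-hex-5-en-2-yl bromoacetate | C[C@H](OC(=O)CBr)CCC=C | intermediate
12 | (2S)-hex-5-en-2-yl (diphenoxyphosphoryl)acetate, fragment A | C[C@H](OC(=O)CP(=O)(Oc1ccccc1)Oc1ccccc1)CCC=C | intermediate
13 | (2E)-but-2-en-1-ol | C/C=C/CO | starting material
14 | [(2R,3R)-3-methyloxiran-2-yl]methanol | C[C@H]1O[C@@H]1CO | intermediate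
15 | (2S,3R)-3,4-dihydroxybutan-2-yl benzoate | C[C@H](OC(=O)c1ccccc1)[C@H](O)CO | intermediate
16 | (2S,3R)-3,4-bis[(tert-butyldimethylsilyl)oxy]butan-2-yl benzoate | C[C@H](OC(=O)c1ccccc1)[C@H](O[Si](C)(C)C(C)(C)C)CO[Si](C)(C)C(C)(C)C | intermediate
17 | (2S,3R)-3,4-bis[(tert-butyldimethylsilyl)oxy]butan-2-ol | C[C@H](O)[C@H](O[Si](C)(C)C(C)(C)C)CO[Si](C)(C)C(C)(C)C | intermediate
18 | prop-2-ynoic acid | C#CC(=O)O | starting material
19 | (2E)-3-iodoprop-2-enoic acid | OC(=O)/C=C/I | intermediate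
20 | (2S,3R)-3,4-bis[(tert-butyldimethylsilyl)oxy]butan-2-yl (2E)-3-iodoprop-2-enoate | C[C@H](OC(=O)/C=C/I)[C@H](O[Si](C)(C)C(C)(C)C)CO[Si](C)(C)C(C)(C)C | intermediate
21 | (2S,3R)-3-[(tert-butyldimethylsilyl)oxy]-4-hydroxybutan-2-yl (2E)-3-iodoprop-2-enoate | C[C@H](OC(=O)/C=C/I)[C@H](O[Si](C)(C)C(C)(C)C)CO | intermediate
22 | (2S,3S)-3-[(tert-butyldimethylsilyl)oxy]-4-oxobutan-2-yl (2E)-3-iodoprop-2-enoate, fragment B | C[C@H](OC(=O)/C=C/I)[C@H](O[Si](C)(C)C(C)(C)C)C=O | intermediate
23 | sodium salt of the alpha-carbanion of 12 (formed in the flask) | C[C@H](OC(=O)[CH-]P(=O)(Oc1ccccc1)Oc1ccccc1)CCC=C.[Na+] | intermediate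
24 | (2S)-hex-5-en-2-yl (2Z,4R,5S)-4-[(tert-butyldimethylsilyl)oxy]-5-{[(2E)-3-iodoprop-2-enoyl]oxy}hex-2-enoate | C=CCC[C@H](C)OC(=O)/C=C\[C@@H](O[Si](C)(C)C(C)(C)C)[C@H](C)OC(=O)/C=C/I | intermediate
25 | (2S,5RS)-5,6-dihydroxyhexan-2-yl (2Z,4R,5S)-4-[(tert-butyldimethylsilyl)oxy]-5-{[(2E)-3-iodoprop-2-enoyl]oxy}hex-2-enoate (formed in the flask) | OCC(O)CC[C@H](C)OC(=O)/C=C\[C@@H](O[Si](C)(C)C(C)(C)C)[C@H](C)OC(=O)/C=C/I | intermediate
26 | (2S)-5-oxopentan-2-yl (2Z,4R,5S)-4-[(tert-butyldimethylsilyl)oxy]-5-{[(2E)-3-iodoprop-2-enoyl]oxy}hex-2-enoate | O=CCC[C@H](C)OC(=O)/C=C\[C@@H](O[Si](C)(C)C(C)(C)C)[C@H](C)OC(=O)/C=C/I | intermediate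
27 | (3Z,5R,6S,9E,11RS,14S)-5-[(tert-butyldimethylsilyl)oxy]-11-hydroxy-6,14-dimethyl-1,7-dioxacyclotetradeca-3,9-diene-2,8-dione (C11 epimers) | C[C@@H]1OC(=O)/C=C/C(O)CC[C@H](C)OC(=O)/C=C\[C@H]1O[Si](C)(C)C(C)(C)C | intermediate
28 | (3Z,5R,6S,9E,14S)-5-[(tert-butyldimethylsilyl)oxy]-6,14-dimethyl-1,7-dioxacyclotetradeca-3,9-diene-2,8,11-trione | C[C@@H]1OC(=O)/C=C/C(=O)CC[C@H](C)OC(=O)/C=C\[C@H]1O[Si](C)(C)C(C)(C)C | intermediate
29 | (6S)-3-{(3Z,5R,6S,9R,14S)-5-[(tert-butyldimethylsilyl)oxy]-6,14-dimethyl-2,8,11-trioxo-1,7-dioxacyclotetradec-3-en-9-yl}-4-hydroxy-6-methyl-5,6-dihydro-2H-pyran-2-one (formed in the flask) | C[C@@H]1OC(=O)[C@@H](C2=C(O)C[C@H](C)OC2=O)CC(=O)CC[C@H](C)OC(=O)/C=C\[C@H]1O[Si](C)(C)C(C)(C)C | intermediate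
30 | (6S)-3,3-bis{(3Z,5R,6S,9R,14S)-5-[(tert-butyldimethylsilyl)oxy]-6,14-dimethyl-2,8,11-trioxo-1,7-dioxacyclotetradec-3-en-9-yl}-6-methyloxane-2,4-dione | C[C@@H]1OC(=O)[C@@H](C2([C@H]3CC(=O)CC[C@H](C)OC(=O)/C=C\[C@@H](O[Si](C)(C)C(C)(C)C)[C@H](C)OC3=O)C(=O)C[C@H](C)OC2=O)CC(=O)CC[C@H](C)OC(=O)/C=C\[C@H]1O[Si](C)(C)C(C)(C)C | intermediate
31 | (6S)-3,3-bis[(3Z,5R,6S,9R,14S)-5-hydroxy-6,14-dimethyl-2,8,11-trioxo-1,7-dioxacyclotetradec-3-en-9-yl]-6-methyloxane-2,4-dione (CNP0083691.2) | C[C@@H]1OC(=O)[C@@H](C2([C@H]3CC(=O)CC[C@H](C)OC(=O)/C=C\[C@@H](O)[C@H](C)OC3=O)C(=O)C[C@H](C)OC2=O)CC(=O)CC[C@H](C)OC(=O)/C=C\[C@H]1O | target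

**Totals**
Total step count: 20. Longest linear sequence: 13 steps (13 → 14 → 15 → 16 → 17 → 20 → 21 → 22 → 24 → 26 → 27 → 28 → 30 → 31, i.e. steps 7–10 and 12–20).

**Steps most likely to fail, with fallbacks**

Step 19 (double Michael addition: the congested quaternary carbon and the facial selectivity rest on substrate control). The fallback sets out from 29 and comes back at 30. Compounds 7 and 28 are combined 1:1 so that the reaction stops at the mono-adduct 29, which is isolated this time. Chlorotrimethylsilane (C[Si](C)(C)Cl) and Et3N in CH2Cl2 at 0 °C turn its acidic enol into the silyl enol ether (6S)-3-{(3Z,5R,6S,9R,14S)-5-[(tert-butyldimethylsilyl)oxy]-6,14-dimethyl-2,8,11-trioxo-1,7-dioxacyclotetradec-3-en-9-yl}-6-methyl-4-[(trimethylsilyl)oxy]-5,6-dihydro-2H-pyran-2-one F1. A Mukaiyama–Michael addition of F1 to a second equivalent of 28 (Sc(OTf)3, 10 mol%, CH2Cl2, −40 °C) then forms the quaternary carbon under Lewis-acid activation of the enedione instead of base catalysis. It gives the trimethylsilyl enol ether of 30 F2, which is hydrolysed to 30 on aqueous work-up.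

Step 17 (Nozaki–Hiyama–Kishi macrocyclisation: oligomerisation or reduction of the iodoacrylate could compete). The fallback replaces it by ring-closing metathesis; it sets out from 17 and comes back at 27.
- Alcohol 17 is acylated with acryloyl chloride (C=CC(=O)Cl) and i-Pr2NEt to (2S,3R)-3,4-bis[(tert-butyldimethylsilyl)oxy]butan-2-yl prop-2-enoate F3.
- HF·pyridine gives (2S,3R)-3-[(tert-butyldimethylsilyl)oxy]-4-hydroxybutan-2-yl prop-2-enoate F4, and Dess–Martin oxidation gives (2S,3S)-3-[(tert-butyldimethylsilyl)oxy]-4-oxobutan-2-yl prop-2-enoate F5.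
- Ando olefination with 12 (through 23) gives (2S)-hex-5-en-2-yl (2Z,4R,5S)-4-[(tert-butyldimethylsilyl)oxy]-5-(prop-2-enoyloxy)hex-2-enoate F6.
- Careful OsO4 (cat.)/NaIO4 cleavage of the terminal alkene passes through (2S,5RS)-5,6-dihydroxyhexan-2-yl (2Z,4R,5S)-4-[(tert-butyldimethylsilyl)oxy]-5-(prop-2-enoyloxy)hex-2-enoate F7 to (2S)-5-oxopentan-2-yl (2Z,4R,5S)-4-[(tert-butyldimethylsilyl)oxy]-5-(prop-2-enoyloxy)hex-2-enoate F8.
- CH2=CHMgBr (C=C[Mg]Br) in THF at −78 °C adds to the aldehyde only and gives (2S,5RS)-5-hydroxyhept-6-en-2-yl (2Z,4R,5S)-4-[(tert-butyldimethylsilyl)oxy]-5-(prop-2-enoyloxy)hex-2-enoate F9.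
- Ring-closing metathesis of the acrylate with the vinyl carbinol (second-generation Grubbs catalyst, toluene, 80 °C, 0.001 M) closes the 14-membered ring as the E enoate 27.

Step 15 (Z-selective olefination with a base-sensitive beta-acyloxy aldehyde). The fallback is a base-free Wittig reaction; it sets out from 11 and comes back at 24. Bromoacetate 11 and PPh3 (toluene, rt) give the phosphonium salt [2-{[(2S)-hex-5-en-2-yl]oxy}-2-oxoethyl]triphenylphosphonium bromide F10. Aqueous NaOH/CH2Cl2 turns it into the stabilised ylide (2S)-hex-5-en-2-yl (triphenyl-λ5-phosphanylidene)acetate F11. Reaction of F11 with aldehyde 22 in MeOH at 0 °C, where alpha-alkoxy aldehydes favour the Z enoate, gives 24 after chromatographic removal of the E isomer.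

**Further compounds**
F1 | step 19 | (6S)-3-{(3Z,5R,6S,9R,14S)-5-[(tert-butyldimethylsilyl)oxy]-6,14-dimethyl-2,8,11-trioxo-1,7-dioxacyclotetradec-3-en-9-yl}-6-methyl-4-[(trimethylsilyl)oxy]-5,6-dihydro-2H-pyran-2-one | C[C@@H]1OC(=O)[C@@H](C2=C(O[Si](C)(C)C)C[C@H](C)OC2=O)CC(=O)CC[C@H](C)OC(=O)/C=C\[C@H]1O[Si](C)(C)C(C)(C)C
F2 | step 19 | trimethylsilyl enol ether of 30 at the ring ketone of the newly attached macrolide (not isolated) | C[C@@H]1OC(=O)[C@@H](C2([C@H]3C=C(O[Si](C)(C)C)CC[C@H](C)OC(=O)/C=C\[C@@H](O[Si](C)(C)C(C)(C)C)[C@H](C)OC3=O)C(=O)C[C@H](C)OC2=O)CC(=O)CC[C@H](C)OC(=O)/C=C\[C@H]1O[Si](C)(C)C(C)(C)C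
F3 | step 17 | (2S,3R)-3,4-bis[(tert-butyldimethylsilyl)oxy]butan-2-yl prop-2-enoate | C[C@H](OC(=O)C=C)[C@H](O[Si](C)(C)C(C)(C)C)CO[Si](C)(C)C(C)(C)C
F4 | step 17 | (2S,3R)-3-[(tert-butyldimethylsilyl)oxy]-4-hydroxybutan-2-yl prop-2-enoate | C[C@H](OC(=O)C=C)[C@H](O[Si](C)(C)C(C)(C)C)CO
F5 | step 17 | (2S,3S)-3-[(tert-butyldimethylsilyl)oxy]-4-oxobutan-2-yl prop-2-enoate | C[C@H](OC(=O)C=C)[C@H](O[Si](C)(C)C(C)(C)C)C=O
F6 | step 17 | (2S)-hex-5-en-2-yl (2Z,4R,5S)-4-[(tert-butyldimethylsilyl)oxy]-5-(prop-2-enoyloxy)hex-2-enoate | C=CCC[C@H](C)OC(=O)/C=C\[C@@H](O[Si](C)(C)C(C)(C)C)[C@H](C)OC(=O)C=C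
F7 | step 17 | (2S,5RS)-5,6-dihydroxyhexan-2-yl (2Z,4R,5S)-4-[(tert-butyldimethylsilyl)oxy]-5-(prop-2-enoyloxy)hex-2-enoate (not isolated) | OCC(O)CC[C@H](C)OC(=O)/C=C\[C@@H](O[Si](C)(C)C(C)(C)C)[C@H](C)OC(=O)C=C
F8 | step 17 | (2S)-5-oxopentan-2-yl (2Z,4R,5S)-4-[(tert-butyldimethylsilyl)oxy]-5-(prop-2-enoyloxy)hex-2-enoate | O=CCC[C@H](C)OC(=O)/C=C\[C@@H](O[Si](C)(C)C(C)(C)C)[C@H](C)OC(=O)C=C
F9 | step 17 | (2S,5RS)-5-hydroxyhept-6-en-2-yl (2Z,4R,5S)-4-[(tert-butyldimethylsilyl)oxy]-5-(prop-2-enoyloxy)hex-2-enoate | C=CC(O)CC[C@H](C)OC(=O)/C=C\[C@@H](O[Si](C)(C)C(C)(C)C)[C@H](C)OC(=O)C=C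
F10 | step 15 | [2-{[(2S)-hex-5-en-2-yl]oxy}-2-oxoethyl]triphenylphosphonium bromide | C[C@H](OC(=O)C[P+](c1ccccc1)(c1ccccc1)c1ccccc1)CCC=C.[Br-]
F11 | step 15 | (2S)-hex-5-en-2-yl (triphenyl-λ5-phosphanylidene)acetate | C[C@H](OC(=O)C=P(c1ccccc1)(c1ccccc1)c1ccccc1)CCC=C
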